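**Retrosynthetic overview**
1. Target ⇐ C14–O bond: 1,3-hydroxyl transposition (C1–OH → C14–OH) of a ten-membered 10(14)-exo-methylene carbinol, formed last, which also places the C1=C10 alkene in the ring (ring-cis).
2. Ten-membered ring ⇐ C1–C10 bond: intramolecular Ni/Cr coupling of a C10 vinyl bromide with a C1 aldehyde (unmasked from the prenyl group by ozonolysis).
3. C6–O ester bond ⇐ Mitsunobu inversion of the 6-epi alcohol with (2Z)-2-(acetoxymethyl)but-2-enoic acid.
4. C6–C7 bond ⇐ chromium-mediated allylation of a linalool-derived aldehyde with an (S)-3-(bromomethyl)butenolide; the lactone ring is made first (esterification, then ring-closing metathesis), the carbocycle second.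
5. Building blocks: (R)-linalool (C4 stereocentre), crotonaldehyde, 2,3-dibromopropene, 2-(bromomethyl)acrylic acid, ethyl but-2-ynoate.

Assumption: commercial (R)-(−)-linalool is used enantiopure (ee upgraded if needed); labels C1–C15 are germacranolide numbering (lactone O on C8, ester on C6, carbinol C4, CH2OH = C14, exo-methylene = C13).

**Step 1**
Reactants: 1 (R)-(−)-linalool
Product: 2 (R)-triethyl[(3,7-dimethylocta-1,6-dien-3-yl)oxy]silane
Conditions: Et3SiOTf, 2,6-lutidine, CH2Cl2, 0 °C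
Reagents that add atoms: triethylsilyl trifluoromethanesulfonate CC[Si](CC)(CC)OS(=O)(=O)C(F)(F)F
Why: Silyl ether formation with a silyl triflate protects the tertiary alcohol (later no lactol with the C1 aldehyde, no transannular ether) and leaves the C4 stereocentre untouched.

**Step 2**
Reactants: 2 (R)-triethyl[(3,7-dimethylocta-1,6-dien-3-yl)oxy]silane
Product: 4 (R)-3,7-dimethyl-3-(triethylsilyloxy)oct-6-en-1-ol, via B-alkyl-9-BBN adduct 3 (not isolated)
Conditions: 9-BBN, THF, 0 °C to rt; then NaOH, H2O2, 0 °C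
Reagents that add atoms: hydrogen peroxide OO; 9-borabicyclo[3.3.1]nonane B1C2CCCC1CCC2 (boron, in 3 only)
Why: Brown hydroboration–oxidation; 9-BBN adds anti-Markovnikov to the monosubstituted vinyl group far faster than to the trisubstituted alkene.

**Step 3**
Reactants: 4 (R)-3,7-dimethyl-3-(triethylsilyloxy)oct-6-en-1-ol
Product: 5 (R)-3,7-dimethyl-3-(triethylsilyloxy)oct-6-enal
Conditions: TEMPO (10 mol %), PhI(OAc)2, CH2Cl2, rt
Reagents that add atoms: none
Why: Nitroxyl-catalysed oxidation of a primary alcohol stops at the aldehyde and does not touch the alkene or silyl ether.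

**Step 4**
Reactants: 6 (E)-crotonaldehyde; 7 2,3-dibromopropene
Product: 9 (4S,5E)-2-bromohepta-1,5-dien-4-ol, via trimethylsilyl ether 8 (not isolated)
Conditions: CrBr3 (10 mol %), Kishi-type chiral oxazoline–sulfonamide ligand (11 mol %, antipode giving the S carbinol), Et3N, cobalt phthalocyanine Co(C32H16N8) (1 mol %), Mn, Me3SiCl, THF, 0 °C; then 1 M HCl
Reagents that add atoms: chlorotrimethylsilane C[Si](C)(C)Cl (silicon, in 8 only)
Why: Catalytic asymmetric Nozaki–Hiyama 2-haloallylation, in which cobalt activates only the allylic C–Br bond and the chiral chromium complex sets C8 (S) by face-selective 1,2-addition.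

**Step 5**
Reactants: 9 (4S,5E)-2-bromohepta-1,5-dien-4-ol; 10 2-(bromomethyl)acrylic acid
Product: 11 (4S,5E)-2-bromohepta-1,5-dien-4-yl 2-(bromomethyl)prop-2-enoate
Conditions: N,N'-diisopropylcarbodiimide, DMAP (5 mol %), CH2Cl2, 0 °C
Reagents that add atoms: none
Why: Steglich esterification at the acyl carbon, so the C8–O bond and its configuration are retained.

**Step 6**
Reactants: 11 (4S,5E)-2-bromohepta-1,5-dien-4-yl 2-(bromomethyl)prop-2-enoate
Product: 12 (5S)-3-(bromomethyl)-5-(2-bromoprop-2-en-1-yl)furan-2(5H)-one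
Conditions: second-generation Hoveyda–Grubbs catalyst RuCl2(H2IMes)(=CH-C6H4-2-OiPr) (5 mol %), toluene, 80 °C
Reagents that add atoms: none
Why: Ring-closing metathesis between the propenyl group and the acrylate closes the butenolide (propene lost), while the vinyl bromide is inert to the ruthenium carbene.

**Step 7**
Reactants: 13 ethyl but-2-ynoate
Product: 15 ethyl (2Z)-2-(hydroxymethyl)but-2-enoate, via vinylalane 14 (not isolated)
Conditions: i-Bu2AlH, N-methylmorpholine N-oxide, THF, 0 °C; then CH2O (gas from paraformaldehyde), −78 °C to rt; aq. Rochelle salt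
Reagents that add atoms: formaldehyde C=O; diisobutylaluminium hydride CC(C)C[AlH]CC(C)C (aluminium, in 14 only)
Why: syn-Hydroalumination of the ynoate followed by aldol-type hydroxymethylation places the ester cis to the methyl group (angelate-type Z geometry).

**Step 8**
Reactants: 15 ethyl (2Z)-2-(hydroxymethyl)but-2-enoate
Product: 16 (2Z)-2-(hydroxymethyl)but-2-enoic acid
Conditions: LiOH, THF/H2O, 0 °C to rt; then 1 M HCl
Reagents that add atoms: lithium hydroxide [Li+].[OH-]
Why: Mild saponification gives the acid without Z-to-E isomerisation.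

**Step 9**
Reactants: 16 (2Z)-2-(hydroxymethyl)but-2-enoic acid
Product: 17 (2Z)-2-(acetoxymethyl)but-2-enoic acid
Conditions: Ac2O, pyridine, CH2Cl2, 0 °C to rt; aq. NaHCO3 then acidification
Reagents that add atoms: acetic anhydride CC(=O)OC(C)=O
Why: O-Acetylation of the primary allylic alcohol; any mixed anhydride is hydrolysed on aqueous work-up.

**Step 10**
Reactants: 5 (R)-3,7-dimethyl-3-(triethylsilyloxy)oct-6-enal; 12 (5S)-3-(bromomethyl)-5-(2-bromoprop-2-en-1-yl)furan-2(5H)-one
Product: 18 (4S,5S)-5-(2-bromoprop-2-en-1-yl)-4-[(1R,3R)-1-hydroxy-3,7-dimethyl-3-(triethylsilyloxy)oct-6-en-1-yl]-3-methylideneoxolan-2-one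
Conditions: CrCl2 (3 equiv), THF, 0 °C to rt
Reagents that add atoms: none
Why: Nozaki–Hiyama allylation with SE2' attack at C7 on the face opposite the C8 substituent (trans lactone); the ring-locked E-type allylchromium in a chair Zimmerman–Traxler transition state is expected to give the anti (6-epi) carbinol, which step 11 inverts.

**Step 11**
Reactants: 18 (the 6-epi alcohol); 17 (2Z)-2-(acetoxymethyl)but-2-enoic acid
Product: 19 (1S,3R)-1-[(2S,3S)-2-(2-bromoprop-2-en-1-yl)-4-methylidene-5-oxooxolan-3-yl]-3,7-dimethyl-3-(triethylsilyloxy)oct-6-en-1-yl (2Z)-2-(acetoxymethyl)but-2-enoate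
Conditions: PPh3, DIAD, toluene, 0 °C to rt
Reagents that add atoms: none
Why: Mitsunobu esterification forms the C6–O bond by SN2 with inversion (sets 6S), and because the carboxylate is the nucleophile the acid is never acyl-activated, so the Z alkene is not isomerised.

**Step 12**
Reactants: 19 (the C6 ester)
Product: 21 (1S,3R)-1-[(2S,3S)-2-(2-bromoprop-2-en-1-yl)-4-methylidene-5-oxooxolan-3-yl]-3-methyl-6-oxo-3-(triethylsilyloxy)hexyl (2Z)-2-(acetoxymethyl)but-2-enoate, via ozonide 20 (not isolated)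
Conditions: O3 (1 equiv, Sudan Red 7B end-point), CH2Cl2, −78 °C; then Me2S, −78 °C to rt
Reagents that add atoms: ozone [O-][O+]=O
Why: Ozonolysis is selective for the electron-rich trisubstituted alkene over the acrylate-type alkenes and the vinyl bromide, and unmasks the C1 aldehyde.

**Step 13**
Reactants: 21 (the bromo-aldehyde)
Product: 22 (3aR,4S,6R,11aS)-9-hydroxy-6-methyl-3,10-dimethylidene-2-oxo-6-(triethylsilyloxy)dodecahydrocyclodeca[b]furan-4-yl (2Z)-2-(acetoxymethyl)but-2-enoate (both C9 epimers)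
Conditions: CrCl2 (10 equiv), NiCl2 (1 mol %), DMSO/THF, rt, slow addition to 2 mM
Reagents that add atoms: none
Why: Intramolecular Nozaki–Hiyama–Kishi reaction: nickel inserts into the vinyl C–Br bond, the alkenyl group is transferred to chromium and adds to the aldehyde; the carbinol configuration is irrelevant because step 14 removes that centre.

**Step 14**
Reactants: 22 (both C9 epimers)
Product: 24 (3aR,4S,6R,9E,11aS)-6-hydroxy-10-(hydroxymethyl)-6-methyl-3-methylidene-2-oxo-2,3,3a,4,5,6,7,8,11,11a-decahydrocyclodeca[b]furan-4-yl (2Z)-2-(acetoxymethyl)but-2-enoate (CNP0313132.1), via transposed triethylsilyl ether 23 (not isolated)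
Conditions: Ph3SiOReO3 (5 mol %), Et2O, −50 to 0 °C; then pyridine, HF·pyridine, THF, 0 °C to rt, same flask
Reagents that add atoms: none
Why: Proposed new method: a heptavalent rhenium–oxo catalyst converts both epimers of the exocyclic 2-methylene-cycloalkanol into one product by reversible perrhenate-ester formation and a chair-like [3,3] oxygen shift from C1 to C14, so the C14–O bond and the endocyclic C1=C10 alkene form together under thermodynamic control (primary alcohol, trisubstituted alkene with C2 and C9 cis in the ring); the closest known reaction is the Ph3SiOReO3-catalysed 1,3-isomerisation of acyclic allylic alcohols, not yet shown for an exocyclic-to-endocyclic shift in a ten-membered carbocycle; HF·pyridine then removes the silyl group and spares the acetate.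

**Compound list**
1 | (R)-(−)-linalool | C=C[C@](C)(O)CCC=C(C)C | starting material
2 | (R)-triethyl[(3,7-dimethylocta-1,6-dien-3-yl)oxy]silane | C=C[C@](C)(O[Si](CC)(CC)CC)CCC=C(C)C | intermediate
3 | 9-[(3S)-3,7-dimethyl-3-(triethylsilyloxy)oct-6-en-1-yl]-9-borabicyclo[3.3.1]nonane (same spatial arrangement as 2; descriptor changes by priority only) | B1(CC[C@](C)(O[Si](CC)(CC)CC)CCC=C(C)C)C2CCCC1CCC2 | intermediate (not isolated)
4 | (R)-3,7-dimethyl-3-(triethylsilyloxy)oct-6-en-1-ol | OCC[C@](C)(O[Si](CC)(CC)CC)CCC=C(C)C | intermediate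
5 | (R)-3,7-dimethyl-3-(triethylsilyloxy)oct-6-enal | O=CC[C@](C)(O[Si](CC)(CC)CC)CCC=C(C)C | intermediate
6 | (E)-crotonaldehyde | C/C=C/C=O | starting material
7 | 2,3-dibromopropene | BrCC(Br)=C | starting material
8 | {[(4S,5E)-2-bromohepta-1,5-dien-4-yl]oxy}trimethylsilane | C/C=C/[C@@H](O[Si](C)(C)C)CC(Br)=C | intermediate (not isolated)
9 | (4S,5E)-2-bromohepta-1,5-dien-4-ol | C/C=C/[C@@H](O)CC(Br)=C | intermediate
10 | 2-(bromomethyl)acrylic acid | C=C(CBr)C(=O)O | starting material
11 | (4S,5E)-2-bromohepta-1,5-dien-4-yl 2-(bromomethyl)prop-2-enoate | C/C=C/[C@@H](OC(=O)C(=C)CBr)CC(Br)=C | intermediate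
12 | (5S)-3-(bromomethyl)-5-(2-bromoprop-2-en-1-yl)furan-2(5H)-one | BrCC1=C[C@H](CC(Br)=C)OC1=O | intermediate
13 | ethyl but-2-ynoate | CCOC(=O)C#CC | starting material
14 | ethyl (2E)-2-(diisobutylalumanyl)but-2-enoate (ester cis to methyl) | CCOC(=O)/C(=C\C)[Al](CC(C)C)CC(C)C | intermediate (not isolated)
15 | ethyl (2Z)-2-(hydroxymethyl)but-2-enoate | CCOC(=O)/C(=C\C)CO | intermediate
16 | (2Z)-2-(hydroxymethyl)but-2-enoic acid | C/C=C(CO)\C(=O)O | intermediate
17 | (2Z)-2-(acetoxymethyl)but-2-enoic acid | C/C=C(COC(C)=O)\C(=O)O | intermediate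
18 | (4S,5S)-5-(2-bromoprop-2-en-1-yl)-4-[(1R,3R)-1-hydroxy-3,7-dimethyl-3-(triethylsilyloxy)oct-6-en-1-yl]-3-methylideneoxolan-2-one | C=C1C(=O)O[C@@H](CC(Br)=C)[C@@H]1[C@H](O)C[C@](C)(O[Si](CC)(CC)CC)CCC=C(C)C | intermediate
19 | (1S,3R)-1-[(2S,3S)-2-(2-bromoprop-2-en-1-yl)-4-methylidene-5-oxooxolan-3-yl]-3,7-dimethyl-3-(triethylsilyloxy)oct-6-en-1-yl (2Z)-2-(acetoxymethyl)but-2-enoate | C=C1C(=O)O[C@@H](CC(Br)=C)[C@@H]1[C@@H](OC(=O)/C(=C\C)COC(C)=O)C[C@](C)(O[Si](CC)(CC)CC)CCC=C(C)C | intermediate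
20 | ozonide of 19: (1S,3R)-1-[(2S,3S)-2-(2-bromoprop-2-en-1-yl)-4-methylidene-5-oxooxolan-3-yl]-5-(5,5-dimethyl-1,2,4-trioxolan-3-yl)-3-methyl-3-(triethylsilyloxy)pentyl (2Z)-2-(acetoxymethyl)but-2-enoate | C=C1C(=O)O[C@@H](CC(Br)=C)[C@@H]1[C@@H](OC(=O)/C(=C\C)COC(C)=O)C[C@](C)(O[Si](CC)(CC)CC)CCC2OOC(C)(C)O2 | intermediate (not isolated)
21 | (1S,3R)-1-[(2S,3S)-2-(2-bromoprop-2-en-1-yl)-4-methylidene-5-oxooxolan-3-yl]-3-methyl-6-oxo-3-(triethylsilyloxy)hexyl (2Z)-2-(acetoxymethyl)but-2-enoate | C=C1C(=O)O[C@@H](CC(Br)=C)[C@@H]1[C@@H](OC(=O)/C(=C\C)COC(C)=O)C[C@](C)(O[Si](CC)(CC)CC)CCC=O | intermediate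
22 | (3aR,4S,6R,11aS)-9-hydroxy-6-methyl-3,10-dimethylidene-2-oxo-6-(triethylsilyloxy)dodecahydrocyclodeca[b]furan-4-yl (2Z)-2-(acetoxymethyl)but-2-enoate, both C9 epimers | C=C1C(=O)O[C@H]2CC(=C)C(O)CC[C@@](C)(O[Si](CC)(CC)CC)C[C@H](OC(=O)/C(=C\C)COC(C)=O)[C@H]12 | intermediate
23 | (3aR,4S,6R,9E,11aS)-10-(hydroxymethyl)-6-methyl-3-methylidene-2-oxo-6-(triethylsilyloxy)-2,3,3a,4,5,6,7,8,11,11a-decahydrocyclodeca[b]furan-4-yl (2Z)-2-(acetoxymethyl)but-2-enoate | C=C1C(=O)O[C@H]2C/C(CO)=C\CC[C@@](C)(O[Si](CC)(CC)CC)C[C@H](OC(=O)/C(=C\C)COC(C)=O)[C@H]12 | intermediate (not isolated)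
24 | (3aR,4S,6R,9E,11aS)-6-hydroxy-10-(hydroxymethyl)-6-methyl-3-methylidene-2-oxo-2,3,3a,4,5,6,7,8,11,11a-decahydrocyclodeca[b]furan-4-yl (2Z)-2-(acetoxymethyl)but-2-enoate | C=C1C(=O)O[C@H]2C/C(CO)=C\CC[C@@](C)(O)C[C@H](OC(=O)/C(=C\C)COC(C)=O)[C@H]12 | target

**Step count:** 14 steps in total.
**Longest linear sequence:** 8 steps (1, 2, 3, 10, 11, 12, 13, 14; the butenolide branch 4, 5, 6, 10–14 is equally long).

**Steps most likely to fail, with fallbacks**

Step 13 (ten-membered Ni/Cr ring closure; risks are oligomerisation, protodebromination and attack of the alkenyl metal on the methylene lactone). The fallback closes the ring by olefin metathesis. It sets out from aldehyde 21: Lombardo methylenation (Zn, CH2Br2, TiCl4, THF) gives the terminal alkene F4. Intermolecular Ni/Cr coupling of its vinyl bromide with formaldehyde (CrCl2, NiCl2 cat., paraformaldehyde, DMF) gives the 2-(hydroxymethyl)allyl diene F5. Ring-closing metathesis (second-generation Hoveyda–Grubbs catalyst, toluene, 80 °C, 1 mM) with loss of ethene gives the ring-cis trisubstituted alkene, which is compound 23, where the route is rejoined for the desilylation of step 14.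

Step 11 (Mitsunobu at a hindered carbinol next to the lactone C7–H; risks are elimination to a diene and phosphine attack on the allylic acetate of 17). The fallback separates inversion from acylation. It sets out from 18: Mitsunobu with formic acid (PPh3, DIAD, THF) gives the inverted formate F1. KHCO3 in MeOH at 0 °C gives the 6S alcohol F2. This is acylated with the mixed anhydride F3 (made from 17, 2,4,6-trichlorobenzoyl chloride and Et3N; then F2, NaHCO3, toluene, 80 °C, without a nucleophilic amine so the Z alkene is kept). This comes back at 19. If step 10 turns out syn-selective and gives F2 directly, the same acylation is used without any inversion.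

Step 14 (the proposed rhenium-catalysed transposition; risks are ionisation with ether formation or an unfavourable equilibrium). The fallback uses known SN2'/SN2 chemistry. It sets out from 22: MsCl, Et3N, CH2Cl2, −20 °C gives the allylic mesylate F6. LiBr in THF converts it by SN2' and equilibration into the primary allylic bromide F7 with the alkene in the ring. HCO2Na in DMF gives the primary formate F8. KHCO3 in MeOH at 0 °C cleaves the formate without touching the acetate and comes back at 23, which is desilylated with HF·pyridine as in step 14.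

**Further compounds**
F1 | step 11 | (1S,3R)-1-[(2S,3S)-2-(2-bromoprop-2-en-1-yl)-4-methylidene-5-oxooxolan-3-yl]-3,7-dimethyl-3-(triethylsilyloxy)oct-6-en-1-yl formate | C=C1C(=O)O[C@@H](CC(Br)=C)[C@@H]1[C@@H](OC=O)C[C@](C)(O[Si](CC)(CC)CC)CCC=C(C)C
F2 | step 11 | (4S,5S)-5-(2-bromoprop-2-en-1-yl)-4-[(1S,3R)-1-hydroxy-3,7-dimethyl-3-(triethylsilyloxy)oct-6-en-1-yl]-3-methylideneoxolan-2-one | C=C1C(=O)O[C@@H](CC(Br)=C)[C@@H]1[C@@H](O)C[C@](C)(O[Si](CC)(CC)CC)CCC=C(C)C
F3 | step 11 | (2Z)-2-(acetoxymethyl)but-2-enoic 2,4,6-trichlorobenzoic anhydride | C/C=C(COC(C)=O)\C(=O)OC(=O)c1c(Cl)cc(Cl)cc1Cl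
F4 | step 13 | (1S,3R)-1-[(2S,3S)-2-(2-bromoprop-2-en-1-yl)-4-methylidene-5-oxooxolan-3-yl]-3-methyl-3-(triethylsilyloxy)hept-6-en-1-yl (2Z)-2-(acetoxymethyl)but-2-enoate | C=C1C(=O)O[C@@H](CC(Br)=C)[C@@H]1[C@@H](OC(=O)/C(=C\C)COC(C)=O)C[C@](C)(O[Si](CC)(CC)CC)CCC=C
F5 | step 13 | (1S,3R)-1-{(2S,3R)-2-[2-(hydroxymethyl)prop-2-en-1-yl]-4-methylidene-5-oxooxolan-3-yl}-3-methyl-3-(triethylsilyloxy)hept-6-en-1-yl (2Z)-2-(acetoxymethyl)but-2-enoate | C=C1C(=O)O[C@@H](CC(=C)CO)[C@@H]1[C@@H](OC(=O)/C(=C\C)COC(C)=O)C[C@](C)(O[Si](CC)(CC)CC)CCC=C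
F6 | step 14 | C9 methanesulfonate of 22 (both epimers) | C=C1C(=O)O[C@H]2CC(=C)C(OS(C)(=O)=O)CC[C@@](C)(O[Si](CC)(CC)CC)C[C@H](OC(=O)/C(=C\C)COC(C)=O)[C@H]12
F7 | step 14 | (3aR,4S,6R,11aS)-10-(bromomethyl)-6-methyl-3-methylidene-2-oxo-6-(triethylsilyloxy)-2,3,3a,4,5,6,7,8,11,11a-decahydrocyclodeca[b]furan-4-yl (2Z)-2-(acetoxymethyl)but-2-enoate (ring-cis alkene) | C=C1C(=O)O[C@H]2C/C(CBr)=C\CC[C@@](C)(O[Si](CC)(CC)CC)C[C@H](OC(=O)/C(=C\C)COC(C)=O)[C@H]12
F8 | step 14 | formate ester of 23 at the C10 hydroxymethyl group | C=C1C(=O)O[C@H]2C/C(COC=O)=C\CC[C@@](C)(O[Si](CC)(CC)CC)C[C@H](OC(=O)/C(=C\C)COC(C)=O)[C@H]12
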